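**Plan**

1. Retrosynthesis: the two isobutyrates and the C2 hydroxymethyl group (Morita–Baylis–Hillman) come off last; the skipped diene is cut between its allylic CH2 and the E-alkene (Suzuki–Miyaura) into an (R)-alkenylboronate and a (5R)-5-(3-oxyprop-1-en-2-yl)cyclohex-2-enone.
2. Enabling feature: in the cyclohexenone ring (C1 is the carbonyl carbon) the β-carbon C3 and the allylic oxygen of the 2-propenyl group on C5 can be 1,3-cis, so the enone is the retro-oxa-Michael form of a 2-oxabicyclo[3.3.1]nonan-7-one in which C3–O and the C1 ketone make a β-alkoxy ketone.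
3. That bicycle is cut at C3–C4 and C5–C6 to a 3-alkoxycyclobutanone whose alkoxy group is a 2-methylidenebut-3-enyl ether: the four-membered ring delivers C6–C1–C2–C3 as a strain-loaded 1,4-dipole (enol carbon C6, oxocarbenium carbon C3), the vinyl group delivers C4–C5.
4. Forward order: ether-linked cyclobutanone (3 steps), then ring opening/Prins closure/enol capture builds the temporary oxane ring and then the carbocycle, base opens the C3–O bridge to the enone, then fragment union, hydroxymethylation and double acylation.
5. Stereochemistry: C5 is set in the key step (a chiral counter-anion selects the oxocarbenium face at C3, the O–CH2 tether forces C5 cis to it, C3 is erased on ring opening); the carbinol centre comes from (S)-2-methylglycidol; the E-alkene from cross-metathesis.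

Key step: step 4

The sense of induction of the chiral acid in step 4 cannot be derived from precedent; which enantiomer gives the (1S,5R)-bicycle is to be established on the first run.

**Step 1**
Reactants: 1 2-ethenyl-2-methyloxirane (isoprene monoxide, racemic)
Product: 2 2-methylidenebut-3-en-1-ol
Conditions: LiN(iPr)2 (1.3 equiv), Et2O, −78 °C to rt; H2O
Reagents that add atoms: none
Why: Lithium amide-mediated isomerisation of an epoxide to an allylic alcohol (syn β-elimination: a methyl proton is removed and the C–O bond at the quaternary carbon breaks) should give the cross-conjugated dienol; the stereocentre of 1 is destroyed, so the racemate serves.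

**Step 2**
Reactants: 2 2-methylidenebut-3-en-1-ol
Product: 3 2-(bromomethyl)buta-1,3-diene
Conditions: PBr3 (0.4 equiv), pyridine (cat.), Et2O, −10 to 0 °C; used at once as a cold ether solution
Reagents that add atoms: phosphorus tribromide BrP(Br)Br
Why: Conversion of a primary allylic alcohol into the bromide through its phosphite ester is standard (SN2; the SN2′ path of this 2-substituted allyl system gives the same compound).

**Step 3**
Reactants: 3 2-(bromomethyl)buta-1,3-diene; 4 3-hydroxycyclobutan-1-one
Product: 5 3-[(2-methylidenebut-3-en-1-yl)oxy]cyclobutan-1-one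
Conditions: Ag2O (1.5 equiv), 4 Å MS, CH2Cl2, rt, dark
Reagents that add atoms: none
Why: Silver-oxide-assisted Williamson-type O-alkylation (halophilic activation of the allylic bromide) etherifies the secondary alcohol without a free alkoxide, which would open the β-hydroxy ketone by retro-aldol cleavage.

**Step 4**
Reactants: 5 3-[(2-methylidenebut-3-en-1-yl)oxy]cyclobutan-1-one
Product: 8 (1S,5R)-4-methylidene-2-oxabicyclo[3.3.1]nonan-7-one, via oxocarbenium enol cation 6 (not isolated), via oxanyl allyl cation 7 (not isolated)
Conditions: imidodiphosphorimidate Brønsted acid (two homochiral 3,3′-bis[3,5-bis(trifluoromethyl)phenyl]-BINOL units, N-triflyl groups; 5 mol %, enantiomer giving the (1S,5R)-bicycle), CHCl3, −40 °C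
Reagents that add atoms: none
Why: Proposed new method: protonation of the ketone of 5 by the confined chiral acid lets the ether oxygen push open the strained ring bond between the alkoxy carbon and an α-carbon (retro-aldol type, driven by release of four-membered-ring strain) to the enol/oxocarbenium ion pair 6, which closes by Prins attack of the vinyl CH2 terminus on the oxocarbenium carbon (future C3–C4 bond of the cyclohexenone) to the exocyclic allyl cation 7 and then by collapse of the enol carbon on the ring terminus of that cation (future C5–C6 bond), returning the proton. The closest known reaction types are the formal [4+2] cycloadditions of 3-alkoxycyclobutanones with alkenes, allylsilanes and carbonyl compounds under stoichiometric achiral Lewis acids, and the catalytic asymmetric Prins cyclisation with confined imidodiphosphorimidate acids; turnover by a chiral Brønsted acid and counter-anion control of this ring-opening cascade have not been shown. The temporary oxane ring closes 6-endo through a chair-like Prins transition state (the more nucleophilic methylidene terminus could only close 5-endo), and the carbocycle closes 6-(enolendo)-exo-trig on the allyl cation (the other terminus would need an eight-membered ring). The stereocentre at the oxocarbenium carbon (C1 of 8) is set by the chiral anion, which ion-pairs with the oxocarbenium and hydrogen-bonds the enol and so differentiates the enantiotopic faces in the C–C bond-forming step; the stereocentre kept in the target (C5 of 8) is fixed relative to it by the O–CH2 tether, because the three-atom bridge can only span the two carbons cis (1,3-diaxial). The step needs regioselectivity (secured by the tether), chemoselectivity for carbonyl activation over protonation of the diene (low temperature, non-nucleophilic anion) and enantioselectivity (catalyst pocket).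

**Step 5**
Reactants: 8 (1S,5R)-4-methylidene-2-oxabicyclo[3.3.1]nonan-7-one
Product: 10 tert-butyl 2-[(1R)-5-oxocyclohex-3-en-1-yl]prop-2-en-1-yl carbonate, via hydroxy enone 9 (not isolated)
Conditions: DBU (1.2 equiv), Boc2O (1.5 equiv), DMAP (10 mol %), CH2Cl2, 0 °C to rt
Reagents that add atoms: di-tert-butyl dicarbonate CC(C)(C)OC(=O)OC(=O)OC(C)(C)C
Why: E1cB (retro-oxa-Michael) opening of the β-alkoxy ketone, whose bridging C–O bond is axial on the cyclohexanone chair and aligned with the enolate π system, unveils the enone and erases the oxygen-bearing stereocentre, while acylation of the freed primary alcohol 9 as its carbonate prevents re-closure; the ring stereocentre is not enolisable and is untouched.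

**Step 6**
Reactants: 11 [(2S)-2-methyloxiran-2-yl]methanol ((S)-2-methylglycidol)
Product: 12 tert-butyldimethyl{[(2R)-2-methyloxiran-2-yl]methoxy}silane
Conditions: TBSCl, imidazole, CH2Cl2, 0 °C to rt
Reagents that add atoms: tert-butyldimethylsilyl chloride CC(C)(C)[Si](C)(C)Cl
Why: Standard silylation of the primary alcohol; no bond to the stereocentre is touched (the descriptor changes from S to R only through the priority rules).

**Step 7**
Reactants: 12 tert-butyldimethyl{[(2R)-2-methyloxiran-2-yl]methoxy}silane
Product: 13 (2R)-1-[(tert-butyldimethylsilyl)oxy]-2-methylbut-3-en-2-ol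
Conditions: Me3S+ I− (3 equiv), n-BuLi (3 equiv), THF, −10 °C to rt; H2O
Reagents that add atoms: trimethylsulfonium iodide C[S+](C)C.[I-]
Why: One-carbon homologation of a terminal epoxide to an allylic alcohol by dimethylsulfonium methylide (attack at the unhindered CH2, then ylide formation at sulfur and elimination of dimethyl sulfide) leaves the C–O bond at the quaternary centre intact, so its configuration is retained.

**Step 8**
Reactants: 13 (2R)-1-[(tert-butyldimethylsilyl)oxy]-2-methylbut-3-en-2-ol; 14 2-ethenyl-4,4,5,5-tetramethyl-1,3,2-dioxaborolane (3 equiv)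
Product: 15 (2R,3E)-1-[(tert-butyldimethylsilyl)oxy]-2-methyl-4-(4,4,5,5-tetramethyl-1,3,2-dioxaborolan-2-yl)but-3-en-2-ol
Conditions: second-generation Hoveyda–Grubbs catalyst (5 mol %), CH2Cl2, 40 °C
Reagents that add atoms: none
Why: Olefin cross-metathesis of a hindered, slowly dimerising tertiary allylic alcohol with excess vinylboronate should give the E-alkenylboronate under thermodynamic control (bulky boronate and quaternary carbinol trans).

**Step 9**
Reactants: 10 tert-butyl 2-[(1R)-5-oxocyclohex-3-en-1-yl]prop-2-en-1-yl carbonate; 15 (2R,3E)-1-[(tert-butyldimethylsilyl)oxy]-2-methyl-4-(4,4,5,5-tetramethyl-1,3,2-dioxaborolan-2-yl)but-3-en-2-ol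
Product: 16 (5R)-5-{(4E,6R)-7-[(tert-butyldimethylsilyl)oxy]-6-hydroxy-6-methylhepta-1,4-dien-2-yl}cyclohex-2-en-1-one
Conditions: Pd(PPh3)4 (5 mol %), THF, 50 °C, no added base
Reagents that add atoms: none
Why: Suzuki–Miyaura allyl–alkenyl coupling: zerovalent palladium ionises the carbonate to a π-allyl complex and tert-butoxide (after loss of CO2), which activates the boronate for transmetalation; both allyl termini are CH2 so only one constitution can form, the alkene geometry of 15 is retained and neither stereocentre is involved.

**Step 10**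
Reactants: 16 (5R)-5-{(4E,6R)-7-[(tert-butyldimethylsilyl)oxy]-6-hydroxy-6-methylhepta-1,4-dien-2-yl}cyclohex-2-en-1-one
Product: 17 (5R)-5-[(4E,6R)-6,7-dihydroxy-6-methylhepta-1,4-dien-2-yl]cyclohex-2-en-1-one
Conditions: HF·pyridine, THF/pyridine, 0 °C
Reagents that add atoms: none
Why: Fluoride cleavage of the primary silyl ether under buffered, non-basic conditions leaves the enone, the skipped diene and the tertiary allylic alcohol untouched.

**Step 11**
Reactants: 17 (5R)-5-[(4E,6R)-6,7-dihydroxy-6-methylhepta-1,4-dien-2-yl]cyclohex-2-en-1-one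
Product: 18 (5R)-5-[(4E,6R)-6,7-dihydroxy-6-methylhepta-1,4-dien-2-yl]-2-(hydroxymethyl)cyclohex-2-en-1-one
Conditions: 37% aq. HCHO (3 equiv), DMAP (0.3 equiv), THF/H2O, rt
Reagents that add atoms: formaldehyde C=O
Why: Morita–Baylis–Hillman α-hydroxymethylation of the cyclic enone (conjugate addition of DMAP, aldol addition to formaldehyde, loss of the amine) installs the C2 hydroxymethyl group; the C5 stereocentre is not acidic.

**Step 12**
Reactants: 18 (5R)-5-[(4E,6R)-6,7-dihydroxy-6-methylhepta-1,4-dien-2-yl]-2-(hydroxymethyl)cyclohex-2-en-1-one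
Product: 19 [(4R)-4-{(4E,6R)-6-hydroxy-6-methyl-7-[(2-methylpropanoyl)oxy]hepta-1,4-dien-2-yl}-6-oxocyclohex-1-en-1-yl]methyl 2-methylpropanoate (CNP0536801.1)
Conditions: (iPrCO)2O (2.4 equiv), pyridine, DMAP (5 mol %), CH2Cl2, 0 °C
Reagents that add atoms: isobutyric anhydride CC(C)C(=O)OC(=O)C(C)C
Why: Acylation by the anhydride under nucleophilic catalysis should esterify the two primary alcohols, whereas the tertiary allylic alcohol does not react at 0 °C.

**Compound list**

1 | 2-ethenyl-2-methyloxirane (racemic) | CC1(C=C)CO1 | starting material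
2 | 2-methylidenebut-3-en-1-ol | C=CC(=C)CO | intermediate
3 | 2-(bromomethyl)buta-1,3-diene | C=CC(=C)CBr | intermediate
4 | 3-hydroxycyclobutan-1-one | O=C1CC(O)C1 | starting material
5 | 3-[(2-methylidenebut-3-en-1-yl)oxy]cyclobutan-1-one | O=C1CC(OCC(=C)C=C)C1 | intermediate
6 | (E)-(3-hydroxybut-3-en-1-ylidene)(2-methylidenebut-3-en-1-yl)oxidanium (enol/oxocarbenium cation, ion pair with the catalyst anion) | C=C(O)C/C=[O+]/CC(=C)C=C | intermediate (not isolated)
7 | (2S)-2-(2-hydroxyprop-2-en-1-yl)-5-methylideneoxan-4-ylium (exocyclic allyl cation, one resonance form) | C=C(O)C[C@@H]1C[CH+]C(=C)CO1 | intermediate (not isolated)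
8 | (1S,5R)-4-methylidene-2-oxabicyclo[3.3.1]nonan-7-one | O=C1C[C@H]2C[C@@H](C1)OCC2=C | intermediate
9 | (5R)-5-(3-hydroxyprop-1-en-2-yl)cyclohex-2-en-1-one | C=C(CO)[C@@H]1CC=CC(=O)C1 | intermediate (not isolated)
10 | tert-butyl 2-[(1R)-5-oxocyclohex-3-en-1-yl]prop-2-en-1-yl carbonate | C=C(COC(=O)OC(C)(C)C)[C@@H]1CC=CC(=O)C1 | intermediate
11 | [(2S)-2-methyloxiran-2-yl]methanol | OC[C@@]1(C)CO1 | starting material
12 | tert-butyldimethyl{[(2R)-2-methyloxiran-2-yl]methoxy}silane | CC(C)(C)[Si](C)(C)OC[C@@]1(C)CO1 | intermediate
13 | (2R)-1-[(tert-butyldimethylsilyl)oxy]-2-methylbut-3-en-2-ol | C=C[C@@](C)(O)CO[Si](C)(C)C(C)(C)C | intermediate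
14 | 2-ethenyl-4,4,5,5-tetramethyl-1,3,2-dioxaborolane | C=CB1OC(C)(C)C(C)(C)O1 | starting material
15 | (2R,3E)-1-[(tert-butyldimethylsilyl)oxy]-2-methyl-4-(4,4,5,5-tetramethyl-1,3,2-dioxaborolan-2-yl)but-3-en-2-ol | CC1(C)OB(/C=C/[C@@](C)(O)CO[Si](C)(C)C(C)(C)C)OC1(C)C | intermediate
16 | (5R)-5-{(4E,6R)-7-[(tert-butyldimethylsilyl)oxy]-6-hydroxy-6-methylhepta-1,4-dien-2-yl}cyclohex-2-en-1-one | C=C(C/C=C/[C@@](C)(O)CO[Si](C)(C)C(C)(C)C)[C@@H]1CC=CC(=O)C1 | intermediate
17 | (5R)-5-[(4E,6R)-6,7-dihydroxy-6-methylhepta-1,4-dien-2-yl]cyclohex-2-en-1-one | C=C(C/C=C/[C@@](C)(O)CO)[C@@H]1CC=CC(=O)C1 | intermediate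
18 | (5R)-5-[(4E,6R)-6,7-dihydroxy-6-methylhepta-1,4-dien-2-yl]-2-(hydroxymethyl)cyclohex-2-en-1-one | C=C(C/C=C/[C@@](C)(O)CO)[C@@H]1CC=C(CO)C(=O)C1 | intermediate
19 | [(4R)-4-{(4E,6R)-6-hydroxy-6-methyl-7-[(2-methylpropanoyl)oxy]hepta-1,4-dien-2-yl}-6-oxocyclohex-1-en-1-yl]methyl 2-methylpropanoate | C=C(C/C=C/[C@@](C)(O)COC(=O)C(C)C)[C@@H]1CC=C(COC(=O)C(C)C)C(=O)C1 | target

**Step count and risks**

Total step count: 12. Longest linear sequence: 9 steps (1, 2, 3, 4, 5, 9, 10, 11, 12).

Steps most likely to fail:

1. Step 4 (proposed new method). What may go wrong: insufficient enantiofacial discrimination in the Prins bond formation, or acid-induced oligomerisation of the diene before the carbonyl is activated. The fallback separates ring construction from enantioselection and sets out from 5. SnCl4 (1.1 equiv, CH2Cl2, −78 °C), the stoichiometric achiral Lewis-acid manifold known for 3-alkoxycyclobutanones and alkenes, should give racemic 4-methylidene-2-oxabicyclo[3.3.1]nonan-7-one F1. DBU and TBSCl open and silylate it to racemic 5-{3-[(tert-butyldimethylsilyl)oxy]prop-1-en-2-yl}cyclohex-2-en-1-one F2. Kinetic resolution by copper-catalysed enantioselective conjugate addition (Et2Zn 0.55 equiv, Cu(OTf)2 1 mol %, BINOL-derived phosphoramidite 2 mol %, toluene, −30 °C, ligand enantiomer chosen to consume the S enone) leaves (5R)-5-{3-[(tert-butyldimethylsilyl)oxy]prop-1-en-2-yl}cyclohex-2-en-1-one F3 and removes the other enantiomer as the trans adduct (3S,5S)-3-ethyl-5-{3-[(tert-butyldimethylsilyl)oxy]prop-1-en-2-yl}cyclohexan-1-one F4. HF·pyridine converts F3 into 9, and Boc2O/DMAP gives 10, where the route is rejoined.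

2. Step 3. What may go wrong: slow O-alkylation of the secondary β-hydroxy ketone while the dienyl bromide is lost by dimerisation or hydrolysis. The fallback builds the four-membered ring on the ether instead of etherifying a preformed ring and sets out from 2. Transfer vinylation (Hg(OAc)2 cat., ethyl vinyl ether, reflux) gives 2-[(ethenyloxy)methyl]buta-1,3-diene F5. Ketene [2+2] cycloaddition with dichloroketene (Cl3CCOCl, Zn–Cu couple, Et2O, slow addition; the enol ether is the most reactive alkene) gives racemic 2,2-dichloro-3-[(2-methylidenebut-3-en-1-yl)oxy]cyclobutan-1-one F6. Reductive dechlorination (Zn, AcOH, rt) returns to the route at 5.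

3. Step 9. What may go wrong: sluggish transmetalation of the hindered alkenylboronate that carries a free tertiary alcohol, with protodeboronation and decay of the π-allyl complex. The fallback moves the fragment union from the C(sp3)–C(sp2) bond to the alkene itself and sets out from 10. Stille allyl–vinyl coupling with tributyl(vinyl)stannane (Pd(PPh3)4, THF, 60 °C) gives (5R)-5-(penta-1,4-dien-2-yl)cyclohex-2-en-1-one F7. E-selective cross-metathesis of its monosubstituted alkene with 13 (second-generation Grubbs catalyst, CH2Cl2, 40 °C; the 1,1-disubstituted alkene and the enone are unreactive) returns to the route at 16.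

**Further compounds**

F1 | step 4 | rac-4-methylidene-2-oxabicyclo[3.3.1]nonan-7-one | O=C1CC2CC(C1)OCC2=C
F2 | step 4 | rac-5-{3-[(tert-butyldimethylsilyl)oxy]prop-1-en-2-yl}cyclohex-2-en-1-one | C=C(CO[Si](C)(C)C(C)(C)C)C1CC=CC(=O)C1
F3 | step 4 | (5R)-5-{3-[(tert-butyldimethylsilyl)oxy]prop-1-en-2-yl}cyclohex-2-en-1-one | C=C(CO[Si](C)(C)C(C)(C)C)[C@@H]1CC=CC(=O)C1
F4 | step 4 | (3S,5S)-3-ethyl-5-{3-[(tert-butyldimethylsilyl)oxy]prop-1-en-2-yl}cyclohexan-1-one | CC[C@H]1C[C@H](C(=C)CO[Si](C)(C)C(C)(C)C)CC(=O)C1
F5 | step 3 | 2-[(ethenyloxy)methyl]buta-1,3-diene | C=COCC(=C)C=C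
F6 | step 3 | rac-2,2-dichloro-3-[(2-methylidenebut-3-en-1-yl)oxy]cyclobutan-1-one | O=C1CC(OCC(=C)C=C)C1(Cl)Cl
F7 | step 9 | (5R)-5-(penta-1,4-dien-2-yl)cyclohex-2-en-1-one | C=CCC(=C)[C@@H]1CC=CC(=O)C1
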